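## Retrosynthetic overview
1. Target 6 ⇒ hydroquinone 5, by methylating only the more acidic OH, the one between the two bromines.
2. 5 ⇒ cut the diaryl ether C–O bond on the ring-A side, not the usual ring-B (Ullmann/SNAr) side. Ring A is used in its oxidised, polarity-reversed form, quinone 2, which accepts at C3 like an enolonium ion. 2,4-Dibromophenol 3 is the O-nucleophile.
3. 2 ⇒ 2,4,6-tribromophenol 1, by oxidative loss of the para bromine.
4. No ring is formed: both benzene rings are bought intact.

Assumption: the SMILES has no stereocentre and the diaryl ether axis rotates freely, so the compound is achiral and no configuration has to be set. Every C–C bond lies inside the two purchased rings, so the only strategic bond is the aryl C–O bond, and the polarity reversal is applied there.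

## Route

Step 1
Reactants: 1 2,4,6-tribromophenol
Product: 2 2,6-dibromo-1,4-benzoquinone
Conditions: fuming HNO3 (d 1.5), 0–5 °C, 30 min; pour on ice; recrystallise from EtOH
Reagents that add atoms: nitric acid, O[N+](=O)[O-]
Why: Oxidative debromination of a 4-halophenol (ipso-nitration para to OH, nitro-to-nitrite rearrangement, loss of the para bromine) is a classical way to this quinone, and the two ortho bromines stay because only the para ipso adduct can collapse to a p-quinone; no stereocentre is formed.

Step 2
Reactants: 2 2,6-dibromo-1,4-benzoquinone (2.3 equiv); 3 2,4-dibromophenol (1.0 equiv)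
Product: 5 3,5-dibromo-2-(2,4-dibromophenoxy)benzene-1,4-diol, via aryloxyquinone 4 (not isolated)
Conditions: K2CO3 (0.3 equiv), 4 Å MS, MeCN, N2, dark, 0 °C → rt, 3 added slowly to 2; then sat. aq. Na2S2O4/EtOAc
Reagents that add atoms: none
Why: Proposed new method: oxidising ring A to the quinone reverses the polarity of its normally nucleophilic ortho carbon, so C3 of 2 (α to C4=O, β to the Br-flanked C1=O, an enolonium-type acceptor) takes up the oxygen of the phenoxide of 3 in an oxa-Michael addition, the adduct tautomerises to 5, a second equivalent of 2 dehydrogenates it to the less electrophilic 4 (which disfavours a second addition), and dithionite returns 5; the closest known reaction type is nucleophilic addition–oxidation of quinones (Thiele–Winter acetoxylation, and the addition of water to 2,6-dihalobenzoquinones at the C–H carbon next to halogen with both halogens kept, a site amines and thiols also use), O-attack is favoured over C-attack because the phenoxide ring is deactivated and blocked at the para and one ortho position, and no stereocentre is formed.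

Step 3
Reactants: 5 3,5-dibromo-2-(2,4-dibromophenoxy)benzene-1,4-diol
Product: 6 3,5-dibromo-2-(2,4-dibromophenoxy)-4-methoxyphenol (target, achiral)
Conditions: TMSCHN2 (1.0 equiv, 2 M in hexanes), PhMe/MeOH 4:1, N2, −20 → 0 °C
Reagents that add atoms: (trimethylsilyl)diazomethane, C[Si](C)(C)C=[N+]=[N-]
Why: In this chemoselective diazoalkane O-methylation the rate-limiting proton transfer to diazomethane (released in situ from TMSCHN2/MeOH) comes from the more acidic OH between the two bromines (estimated pKa ≈ 7, against ≈ 8.5 for the OH next to OAr), the methyldiazonium–phenoxide ion pair collapses at once, and the base-free medium protects the hydroquinone from air oxidation and leaves the C–Br bonds and the diaryl ether untouched; no stereocentre is formed.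

## Compound list
1 | 2,4,6-tribromophenol | Oc1c(Br)cc(Br)cc1Br | starting material
2 | 2,6-dibromo-1,4-benzoquinone | O=C1C=C(Br)C(=O)C(Br)=C1 | intermediate
3 | 2,4-dibromophenol | Oc1ccc(Br)cc1Br | starting material
4 | 3,5-dibromo-2-(2,4-dibromophenoxy)cyclohexa-2,5-diene-1,4-dione | O=C1C=C(Br)C(=O)C(Br)=C1Oc1ccc(Br)cc1Br | intermediate (not isolated)
5 | 3,5-dibromo-2-(2,4-dibromophenoxy)benzene-1,4-diol | Oc1cc(Br)c(O)c(Br)c1Oc1ccc(Br)cc1Br | intermediate
6 | 3,5-dibromo-2-(2,4-dibromophenoxy)-4-methoxyphenol (achiral) | COc1c(Br)cc(O)c(Oc2ccc(Br)cc2Br)c1Br | target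

## Step count and risks
Total steps: 3. Longest linear sequence: 3 (1 → 2 → 5 → 6).

**Risk 1, step 2.**
- Failure modes: ipso displacement of a bromine instead of C–H addition, C-arylation, or base-induced semiquinone formation and decay of 2.
- Fallback: it sets out from 2 and comes back at 4, which is then reduced with dithionite to 5 as in step 2.
- Thiele–Winter acetoxylation of 2 (Ac2O, cat. H2SO4) puts oxygen on the same carbon and gives 3,5-dibromobenzene-1,2,4-triyl triacetate F1.
- HCl/MeOH frees 3,5-dibromobenzene-1,2,4-triol F2.
- FeCl3 oxidises it to 3,5-dibromo-2-hydroxy-1,4-benzoquinone F3, in which only the oxygen to be arylated is still an OH.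
- The potassium salt of F3 is O-arylated in toluene at 80–110 °C with bis(2,4-dibromophenyl)iodonium triflate F4, made in one pot from 1,3-dibromobenzene, I2, mCPBA and TfOH.
- The arylation is a ligand coupling on iodine(III), so ring B now serves as the polarity-reversed aryl-cation partner. C-arylation is blocked by the neighbouring bromine.

**Risk 2, step 3.**
- Failure modes: methylation of the other OH, or of both.
- Check: the OMe of 6 shows no NOE to an aromatic H, whereas the wrong isomer shows OMe/H-6.
- Fallback: it sets out from 4 (isolated by leaving out the dithionite wash) and comes back at 6.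
- Trimethyl phosphite in toluene (Ramirez reaction of quinones) attacks the less hindered carbonyl oxygen. This releases the better-stabilised phenoxide between the two bromines, which is methylated by the methoxyphosphonium centre.
- The product is 3,5-dibromo-2-(2,4-dibromophenoxy)-4-methoxyphenyl dimethyl phosphate F5.
- NaOH in aqueous dioxane at 60 °C then cleaves the P–OAr bond and gives 6.

**Risk 3, step 1.**
- Failure modes: nitrodebromination stopping at 2,6-dibromo-4-nitrophenol, or over-oxidation.
- Fallback: it sets out from 1 and comes back at 2.
- PhI(OAc)2 in MeOH dearomatises 1 by para ipso-methoxylation, and the bromide is solvolysed, giving the isolable quinone monoketal 2,6-dibromo-4,4-dimethoxycyclohexa-2,5-dien-1-one F6.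
- Aqueous TFA hydrolyses F6 to 2.

## Further compounds
F1 | step 2 | 3,5-dibromobenzene-1,2,4-triyl triacetate | CC(=O)Oc1cc(Br)c(OC(C)=O)c(Br)c1OC(C)=O
F2 | step 2 | 3,5-dibromobenzene-1,2,4-triol | Oc1cc(Br)c(O)c(Br)c1O
F3 | step 2 | 3,5-dibromo-2-hydroxy-1,4-benzoquinone | O=C1C=C(Br)C(=O)C(Br)=C1O
F4 | step 2 | bis(2,4-dibromophenyl)iodonium triflate | Brc1ccc([I+]c2ccc(Br)cc2Br)c(Br)c1.[O-]S(=O)(=O)C(F)(F)F
F5 | step 3 | 3,5-dibromo-2-(2,4-dibromophenoxy)-4-methoxyphenyl dimethyl phosphate | COc1c(Br)cc(OP(=O)(OC)OC)c(Oc2ccc(Br)cc2Br)c1Br
F6 | step 1 | 2,6-dibromo-4,4-dimethoxycyclohexa-2,5-dien-1-one | COC1(OC)C=C(Br)C(=O)C(Br)=C1
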